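**Plan**
- Enabling feature: the only stereocentre is the methine carbon of the Ar2CH–CH2Ar unit. It carries two 2,4-dihydroxyphenyl rings (A and B) that differ only by the (E)-3,5-dihydroxystyryl group at C5 of ring B. Without that group a mirror plane runs through the methine C–H and the CH2–ring C arm, so rings A and B are enantiotopic.
- Cuts: first C5(ring B)–CH= of the styryl unit (ring D), then methine C–CH2 (ring C arm), then two C5–Br helper bonds. This leads back to 2,2',4,4'-tetrahydroxybenzophenone, 3,5-dimethoxybenzyl chloride and 3,5-dihydroxybenzaldehyde; all four benzene rings are bought.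
- Forward: the benzophenone (rings A and B) is methylated and brominated at both C5. Ring C is added as a benzyl Grignard reagent, the carbinol is reduced to the achiral dibromide, and methyl is exchanged for acetyl. Ring D is joined last as 3,5-diacetoxystyrene.
- Stereochemistry: a chiral Pd catalyst chooses one of the two enantiotopic C5–Br bonds in a desymmetrising Mizoroki–Heck reaction. The same event forms the stilbene bond, fixes the E geometry (syn insertion, syn elimination) and creates the stereocentre.
- Helpers: the spectator bromine on ring A is removed by Pd/formate reduction, and the eight acetyl groups by ammonolysis.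

Key step: step 7

Assumption: the sense of induction of a new desymmetrisation cannot be predicted, so BI-DIME stands for whichever ligand antipode gives the required bromostilbene enantiomer; both antipodes are commercial, and the residual bromine allows the assignment by anomalous-dispersion X-ray analysis.

**Step 1**
Reactants: 1 2,2',4,4'-tetrahydroxybenzophenone
Product: 2 2,2',4,4'-tetramethoxybenzophenone
Conditions: MeI (6 equiv), K2CO3 (6 equiv), DMF, 50 °C
Reagents that add atoms: iodomethane, CI
Why: Williamson ether synthesis in which excess MeI/K2CO3 in DMF also alkylates the two carbonyl-chelated 2-OH groups, giving ethers that survive the Grignard and acid steps that follow.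

**Step 2**
Reactants: 2 2,2',4,4'-tetramethoxybenzophenone
Product: 3 bis(5-bromo-2,4-dimethoxyphenyl)methanone
Conditions: NBS (2.1 equiv), MeCN, 0 °C to rt, dark
Reagents that add atoms: N-bromosuccinimide, O=C1CCC(=O)N1Br
Why: Electrophilic aromatic bromination goes to C5 of each ring (para to 2-OMe, ortho to 4-OMe, meta to C=O) because C3 is shielded between two methoxy groups, and it is done before the more nucleophilic ring C is present.

**Step 3**
Reactants: 3 bis(5-bromo-2,4-dimethoxyphenyl)methanone; 4 3,5-dimethoxybenzyl chloride
Product: 6 1,1-bis(5-bromo-2,4-dimethoxyphenyl)-2-(3,5-dimethoxyphenyl)ethan-1-ol, via 3,5-dimethoxybenzylmagnesium chloride 5 (not isolated)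
Conditions: i) 4, Mg, THF, 0 °C, slow addition; ii) 3, LaCl3·2LiCl (30 mol %), THF, 0 °C to rt; aq NH4Cl
Reagents that add atoms: magnesium, [Mg] (retained in 5 only)
Why: Grignard 1,2-addition to a non-enolisable diaryl ketone whose hindered carbonyl is activated by the lanthanum salt, at a temperature where a benzylic Grignard reagent does not exchange with electron-rich aryl bromides.

**Step 4**
Reactants: 6 1,1-bis(5-bromo-2,4-dimethoxyphenyl)-2-(3,5-dimethoxyphenyl)ethan-1-ol
Product: 7 1,1-bis(5-bromo-2,4-dimethoxyphenyl)-2-(3,5-dimethoxyphenyl)ethane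
Conditions: Et3SiH (3 equiv), TFA (10 equiv), CH2Cl2, 0 °C
Reagents that add atoms: none
Why: Ionic hydrogenation (Kursanov–Parnes) in which TFA ionises the carbinol to a carbenium ion stabilised by two 2,4-dimethoxyphenyl rings and Et3SiH delivers hydride, leaving C–Br and OMe untouched and giving an achiral, mirror-symmetric product.

**Step 5**
Reactants: 7 1,1-bis(5-bromo-2,4-dimethoxyphenyl)-2-(3,5-dimethoxyphenyl)ethane
Product: 9 1,1-bis(2,4-diacetoxy-5-bromophenyl)-2-(3,5-diacetoxyphenyl)ethane, via hexaphenol dibromide 8 (not isolated)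
Conditions: i) BBr3 (9 equiv), CH2Cl2, −78 °C to rt; ice/H2O, EtOAc extraction; ii) Ac2O, pyridine, DMAP (cat.), rt
Reagents that add atoms: acetic anhydride, CC(=O)OC(C)=O
Why: BBr3 aryl methyl ether cleavage followed by O-acetylation places the only harsh deprotection where there is neither an alkene nor a stereocentre, and the acetates make the bromoarenes less electron-rich for oxidative addition and can later be removed without acid.

**Step 6**
Reactants: 10 3,5-dihydroxybenzaldehyde
Product: 12 3,5-diacetoxystyrene (5-ethenyl-1,3-phenylene diacetate), via 3,5-dihydroxystyrene 11 (not isolated)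
Conditions: i) MePPh3Br (1.3 equiv), KOt-Bu (3.4 equiv), THF, 0 °C to rt; aq NH4Cl; ii) crude 11, Ac2O, pyridine, 0 °C to rt
Reagents that add atoms: methyltriphenylphosphonium bromide, C[P+](c1ccccc1)(c1ccccc1)c1ccccc1.[Br-]; acetic anhydride, CC(=O)OC(C)=O
Why: Wittig methylenation with extra base for the two phenols, whose meta-phenoxides are not conjugated with the aldehyde and so do not deactivate it, followed by direct acetylation of the polymerisation-prone vinylresorcinol.

**Step 7**
Reactants: 9 1,1-bis(2,4-diacetoxy-5-bromophenyl)-2-(3,5-diacetoxyphenyl)ethane; 12 3,5-diacetoxystyrene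
Product: 13 4-[(1R)-1-(2,4-diacetoxy-5-bromophenyl)-2-(3,5-diacetoxyphenyl)ethyl]-6-[(E)-2-(3,5-diacetoxyphenyl)ethenyl]-1,3-phenylene diacetate
Conditions: Pd2(dba)3 (2.5 mol %), BI-DIME (6 mol %, whichever antipode gives 13), Cy2NMe (1.5 equiv), 12 (0.95 equiv), BHT (trace), 1,4-dioxane, 45 °C, Ar; unreacted 9 recycled
Reagents that add atoms: none
Why: Proposed new method: monoligated L*Pd(0) inserts into one of the two enantiotopic C5–Br bonds of mirror-symmetric 9, styrene 12 then undergoes syn-carbopalladation at its terminal carbon and syn-β-hydride elimination to the E-stilbene, and Cy2NMe regenerates Pd(0), with no ring being closed. The closest known reaction types are the Mizoroki–Heck arylation of styrenes with aryl bromides under bulky electron-rich phosphines and the catalytic desymmetrisation of prochiral bis(bromoaryl)methanes by enantiotopic C–Br selection in Suzuki–Miyaura and Ullmann couplings, whereas an intermolecular Heck version with the bromine meta to the prochiral carbon has not been shown. No bond at the methine carbon is touched, yet it becomes stereogenic, and its configuration is controlled solely by the chiral phosphine in the oxidative-addition step. Allylic-type strain from the 2-acetoxy groups should hold the methine C–H in the plane of each ring, so that one π-face of each bromoarene is flanked by the CH2–ring C arm and the other by the sister ring, mirror-wise in rings A and B, which turns the choice of ring into π-face recognition only three bonds from the reacting carbon. Mono- over double coupling is secured by keeping 12 limiting, and any second coupling should consume mainly the minor enantiomer (it retains the faster-reacting C–Br bond) to give the achiral, separable bis-stilbene, which should raise the ee of 13. Site selectivity is absolute because only C5 of rings A and B carries bromine, the acetoxy groups make these bromides reactive at a mild temperature, and the neutral halide pathway gives β-arylation and the E-olefin.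

**Step 8**
Reactants: 13 (R)-bromostilbene octaacetate
Product: 14 4-[(1S)-1-(2,4-diacetoxyphenyl)-2-(3,5-diacetoxyphenyl)ethyl]-6-[(E)-2-(3,5-diacetoxyphenyl)ethenyl]-1,3-phenylene diacetate
Conditions: Pd(PPh3)4 (5 mol %), HCO2H (3 equiv), Et3N (4 equiv), DMF, 70 °C, Ar, dark
Reagents that add atoms: none
Why: Palladium-catalysed formate hydrodehalogenation (oxidative addition, formate exchange, decarboxylation, C–H reductive elimination) removes the spectator bromine without touching the methine carbon, and the descriptor changes from R to S only because ring A loses CIP priority.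

**Step 9**
Reactants: 14 (S)-stilbene octaacetate
Product: 15 4-[(1S)-1-(2,4-dihydroxyphenyl)-2-(3,5-dihydroxyphenyl)ethyl]-6-[(E)-2-(3,5-dihydroxyphenyl)ethenyl]benzene-1,3-diol (target)
Conditions: NH3 (7 M in MeOH, degassed), 0 °C to rt, Ar, dark; evaporation, Sephadex LH-20
Reagents that add atoms: none
Why: Ammonolysis of the eight aryl acetates is fast, metal-free and non-acidic, which avoids acid-induced cyclisation of the 2-hydroxystilbene and retro-Friedel–Crafts scrambling of the electron-rich diarylmethine.

**Compound list**
1 | 2,2',4,4'-tetrahydroxybenzophenone | O=C(c1ccc(O)cc1O)c1ccc(O)cc1O | starting material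
2 | 2,2',4,4'-tetramethoxybenzophenone | O=C(c1ccc(OC)cc1OC)c1ccc(OC)cc1OC | intermediate
3 | bis(5-bromo-2,4-dimethoxyphenyl)methanone | O=C(c1cc(Br)c(OC)cc1OC)c1cc(Br)c(OC)cc1OC | intermediate
4 | 3,5-dimethoxybenzyl chloride | ClCc1cc(OC)cc(OC)c1 | starting material
5 | 3,5-dimethoxybenzylmagnesium chloride (not isolated) | Cl[Mg]Cc1cc(OC)cc(OC)c1 | intermediate
6 | 1,1-bis(5-bromo-2,4-dimethoxyphenyl)-2-(3,5-dimethoxyphenyl)ethan-1-ol | OC(Cc1cc(OC)cc(OC)c1)(c1cc(Br)c(OC)cc1OC)c1cc(Br)c(OC)cc1OC | intermediate
7 | 1,1-bis(5-bromo-2,4-dimethoxyphenyl)-2-(3,5-dimethoxyphenyl)ethane | COc1cc(CC(c2cc(Br)c(OC)cc2OC)c2cc(Br)c(OC)cc2OC)cc(OC)c1 | intermediate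
8 | 4,4'-[2-(3,5-dihydroxyphenyl)ethane-1,1-diyl]bis(6-bromobenzene-1,3-diol) (hexaphenol dibromide, not isolated) | Oc1cc(CC(c2cc(Br)c(O)cc2O)c2cc(Br)c(O)cc2O)cc(O)c1 | intermediate
9 | 1,1-bis(2,4-diacetoxy-5-bromophenyl)-2-(3,5-diacetoxyphenyl)ethane | CC(=O)Oc1cc(CC(c2cc(Br)c(OC(C)=O)cc2OC(C)=O)c2cc(Br)c(OC(C)=O)cc2OC(C)=O)cc(OC(C)=O)c1 | intermediate
10 | 3,5-dihydroxybenzaldehyde | O=Cc1cc(O)cc(O)c1 | starting material
11 | 3,5-dihydroxystyrene (not isolated) | C=Cc1cc(O)cc(O)c1 | intermediate
12 | 3,5-diacetoxystyrene | C=Cc1cc(OC(C)=O)cc(OC(C)=O)c1 | intermediate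
13 | (R)-bromostilbene octaacetate (E-olefin, Br at C5 of ring A) | CC(=O)Oc1cc(OC(C)=O)cc(/C=C/c2cc([C@@H](Cc3cc(OC(C)=O)cc(OC(C)=O)c3)c3cc(Br)c(OC(C)=O)cc3OC(C)=O)c(OC(C)=O)cc2OC(C)=O)c1 | intermediate
14 | (S)-stilbene octaacetate (E-olefin) | CC(=O)Oc1cc(OC(C)=O)cc(/C=C/c2cc([C@@H](Cc3cc(OC(C)=O)cc(OC(C)=O)c3)c3ccc(OC(C)=O)cc3OC(C)=O)c(OC(C)=O)cc2OC(C)=O)c1 | intermediate
15 | 4-[(1S)-1-(2,4-dihydroxyphenyl)-2-(3,5-dihydroxyphenyl)ethyl]-6-[(E)-2-(3,5-dihydroxyphenyl)ethenyl]benzene-1,3-diol | Oc1cc(O)cc(/C=C/c2cc([C@@H](Cc3cc(O)cc(O)c3)c3ccc(O)cc3O)c(O)cc2O)c1 | target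

**Step count**
Total step count: 9. Longest linear sequence: 8 (steps 1–5 and 7–9).

**Steps most likely to fail**

Step 7. The catalyst may discriminate poorly between the two enantiotopic C–Br bonds, or the reaction may run on to double coupling. The fallback sets out from 9 and 12 and takes the stereochemistry from a resolution instead of from catalysis.
- A conventional Mizoroki–Heck reaction (Pd(OAc)2, P(o-tol)3, Et3N, MeCN, 85 °C) with 9 in twofold excess should give the racemic bromostilbene octaacetate F1, and unreacted 9 is recovered.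
- Preparative SFC on an immobilised amylose carbamate phase then separates the enantiomers.
- The unwanted (S)-bromostilbene octaacetate F2 is discarded, and the (R)-enantiomer is 13, where the route is rejoined.

Step 8. Palladium hydride may cause transfer hydrogenation or E/Z scrambling of the stilbene in competition with C–Br reduction. The fallback sets out from 13, reverses the order of the two unmasking operations and uses no metal hydride.
- Ammonolysis (NH3/MeOH, Ar) should give the (R)-bromo-octaphenol F3.
- The 6-bromoresorcinol ring of F3 is then debrominated with Na2SO3 in degassed H2O/EtOH at 50–60 °C.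
- This is the known halophilic reduction of bromoresorcinols through their keto tautomer, acting on bromine para to a hydroxyl group, and it leaves alkenes alone. The route is rejoined at 15.

Step 3. Addition to the hindered, electron-rich carbonyl group may be sluggish while the benzylic Grignard reagent is lost to Wurtz homocoupling. The fallback sets out from 3 and replaces carbonyl addition by substitution at a benzhydryl carbon.
- NaBH4 in THF/MeOH should give the bis(5-bromo-2,4-dimethoxyphenyl)methanol F4.
- SOCl2 in CH2Cl2 at 0 °C converts it into the bis(5-bromo-2,4-dimethoxyphenyl)methyl chloride F5, which is used crude.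
- F5 is coupled with the Grignard reagent 5 in THF at −40 °C (classical benzhydryl chloride/benzyl Grignard coupling). This rejoins the route at 7 and makes step 4 unnecessary.

**Further compounds**
F1 | step 7 | racemic bromostilbene octaacetate (rac-13) | CC(=O)Oc1cc(OC(C)=O)cc(/C=C/c2cc(C(Cc3cc(OC(C)=O)cc(OC(C)=O)c3)c3cc(Br)c(OC(C)=O)cc3OC(C)=O)c(OC(C)=O)cc2OC(C)=O)c1
F2 | step 7 | (S)-bromostilbene octaacetate (ent-13) | CC(=O)Oc1cc(OC(C)=O)cc(/C=C/c2cc([C@H](Cc3cc(OC(C)=O)cc(OC(C)=O)c3)c3cc(Br)c(OC(C)=O)cc3OC(C)=O)c(OC(C)=O)cc2OC(C)=O)c1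
F3 | step 8 | 4-[(1R)-1-(5-bromo-2,4-dihydroxyphenyl)-2-(3,5-dihydroxyphenyl)ethyl]-6-[(E)-2-(3,5-dihydroxyphenyl)ethenyl]benzene-1,3-diol | Oc1cc(O)cc(/C=C/c2cc([C@@H](Cc3cc(O)cc(O)c3)c3cc(Br)c(O)cc3O)c(O)cc2O)c1
F4 | step 3 | bis(5-bromo-2,4-dimethoxyphenyl)methanol | OC(c1cc(Br)c(OC)cc1OC)c1cc(Br)c(OC)cc1OC
F5 | step 3 | bis(5-bromo-2,4-dimethoxyphenyl)methyl chloride | ClC(c1cc(Br)c(OC)cc1OC)c1cc(Br)c(OC)cc1OC
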